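**Retrosynthetic overview**
1. Target 23 comes from macrocyclic tert-butyl enoate 17. The C14 ester is taken down to CH2OAc, and the C8 chloroacetate is converted into the hydroxyacetate.
2. Key disconnection is C8–C9. An α-acyloxyalkyl radical at C8 closes the ten-membered ring (10-endo) onto the free acrylate terminus C9 of a Baylis–Hillman acetate. Loss of the C1 acetate then gives the C1=C10 alkene.
3. C6–C7 is made by a catalytic asymmetric chromium allylation of aldehyde 7 with dienyl bromide 11, which gives the cis α-methylene lactone directly.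
4. C4 comes from an enzymatic Baeyer–Villiger desymmetrisation of 4-methylcyclohexanone. Both acrylate units come from Baylis–Hillman reactions.
5. Ring order: lactone first (step 7), ten-membered carbocycle second (step 9).

Assumption: locants are germacrane-type (ring C1–C10 with the C1=C10 alkene, C4 methyl-bearing, C6 lactone O-bearing, C7 ring fusion, C8 ester-bearing; C11–C13 α-methylene lactone carbons, C14 = CH2OAc carbon, C15 = methyl), and C1 in 5–16 is carried as an epimer mixture on purpose because it becomes sp2 in step 9.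

Step 1
Reactants: 1 4-methylcyclohexanone
Product: 2 (5S)-5-methyloxepan-2-one
Conditions: cyclohexanone monooxygenase, NADP+ (cat.), glucose dehydrogenase, D-glucose, air, Tris buffer pH 8, 25 °C
Reagents that add atoms: dioxygen, O=O
Why: Enzymatic Baeyer–Villiger desymmetrisation in which only one of the two enantiotopic α-CH2 groups migrates, so C4 is fixed as S (above 98% ee for this substrate) and the two chain ends come out differentiated (C1 acyl, C6 O-alkyl).

Step 2
Reactants: 2 (5S)-5-methyloxepan-2-one
Product: 3 (4S)-6-hydroxy-4-methylhexanal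
Conditions: i-Bu2AlH (1.05 equiv), CH2Cl2, −78 °C; aq. potassium sodium tartrate
Reagents that add atoms: none
Why: Partial lactone reduction, where the aluminium hemiacetal is stable at −78 °C and releases the C1 aldehyde only on work-up, leaving C4 untouched.

Step 3
Reactants: 3 (4S)-6-hydroxy-4-methylhexanal; 4 tert-butyl acrylate
Product: 5 tert-butyl (6S)-3,8-dihydroxy-6-methyl-2-methylideneoctanoate (C3 epimers)
Conditions: DABCO (1 equiv), 4 (3 equiv), 1,4-dioxane/H2O 1:1, 25 °C, 4 d
Reagents that add atoms: none
Why: Morita–Baylis–Hillman reaction, which tolerates the free primary alcohol and joins C1 to C10 while leaving C9 as an unsubstituted acrylate terminus; the new carbinol (C1) needs no control.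

Step 4
Reactants: 5 tert-butyl (6S)-3,8-dihydroxy-6-methyl-2-methylideneoctanoate
Product: 7 tert-butyl (6S)-3-acetoxy-6-methyl-2-methylidene-8-oxooctanoate, via hydroxy aldehyde 6 (not isolated)
Conditions: TEMPO (10 mol %), PhI(OAc)2 (1.1 equiv), CH2Cl2, 25 °C; then Ac2O, pyridine, DMAP (cat.), 0 °C
Reagents that add atoms: acetic anhydride, CC(=O)OC(C)=O
Why: The oxoammonium (TEMPO) oxidation takes the unhindered primary alcohol much faster than the electron-poor secondary allylic one, and acetylation in the same flask then turns the C1 hydroxyl into the leaving group needed in step 9.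

Step 5
Reactants: 8 acrolein; 9 methyl acrylate
Product: 10 methyl 3-hydroxy-2-methylidenepent-4-enoate (racemic)
Conditions: DABCO (15 mol %), neat, 0 to 25 °C
Reagents that add atoms: none
Why: Morita–Baylis–Hillman reaction with acrolein acting as the aldehyde partner; the stereocentre is erased in step 6.

Step 6
Reactants: 10 methyl 3-hydroxy-2-methylidenepent-4-enoate
Product: 11 methyl (2Z)-2-(bromomethyl)penta-2,4-dienoate
Conditions: PBr3 (0.4 equiv), Et2O, −10 °C
Reagents that add atoms: phosphorus tribromide, BrP(Br)Br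
Why: SN2′ bromination of a Baylis–Hillman alcohol, which gives the conjugated Z bromide (vinyl group cis to CH2Br), the geometry that leads to the syn adduct in step 7.

Step 7
Reactants: 7 tert-butyl (6S)-3-acetoxy-6-methyl-2-methylidene-8-oxooctanoate; 11 methyl (2Z)-2-(bromomethyl)penta-2,4-dienoate
Product: 14 tert-butyl (6S)-3-acetoxy-7-[(2S,3S)-3-ethenyl-4-methylidene-5-oxooxolan-2-yl]-6-methyl-2-methylideneheptanoate, via silyl ether 12 (not isolated), via hydroxy ester 13 (not isolated)
Conditions: CrCl2 (10 mol %), C2-symmetric 3,6-di-tert-butyl-1,8-bis(4-isopropyl-4,5-dihydrooxazol-2-yl)carbazole (12 mol %), Mn powder, Me3SiCl, THF, 0 °C; then 1 M HCl, THF, 25 °C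
Reagents that add atoms: none
Why: Catalytic asymmetric Nozaki–Hiyama-type 2-(alkoxycarbonyl)allylation in which the allylchromium reacts at C7 through a six-membered chair, the vinyl group cis to CH2Cr gives the syn adduct (hence the cis lactone after acid lactonisation), and the ligand antipode is chosen so that the aldehyde face leading to 6S,7S is attacked regardless of the remote C4 centre.

Step 8
Reactants: 14 vinyl cis-lactone
Product: 15 tert-butyl (6S)-3-acetoxy-7-[(2S,3S)-3-formyl-4-methylidene-5-oxooxolan-2-yl]-6-methyl-2-methylideneheptanoate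
Conditions: O3, CH2Cl2, −78 °C, Sudan Red 7B end point; PPh3; used crude at once
Reagents that add atoms: ozone, [O-][O+]=O
Why: Chemoselective ozonolysis, since the isolated vinyl group reacts far faster than the two ester-conjugated methylene groups, and the neutral work-up avoids enolisation at C7.

Step 9
Reactants: 15 formyl cis-lactone
Product: 17 tert-butyl (3aS,4S,6E,10S,11aS)-4-(chloroacetoxy)-10-methyl-3-methylidene-2-oxo-2,3,3a,4,5,8,9,10,11,11a-decahydrocyclodeca[b]furan-6-carboxylate, via bromoalkyl ester 16 (not isolated)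
Conditions: ClCH2COBr (1.05 equiv, from ClCH2COCl/Me3SiBr), ZnBr2 (2 mol %), CH2Cl2, −20 °C; evaporate; PhH (1 mM), Cp2TiCl (2.3 equiv, from Cp2TiCl2/Zn, 0.05 M in THF) by syringe pump over 12 h, 25 °C
Reagents that add atoms: chloroacetyl bromide, O=C(Br)CCl
Why: Proposed new method: the acyl bromide adds to the aldehyde to give an anomeric-type 1-bromoalkyl ester, trivalent titanium abstracts the bromine (as it does from glycosyl bromides), the C8 α-acyloxyalkyl radical adds 10-endo to the unsubstituted acrylate terminus C9, a second Cp2TiCl captures the C10 radical as a titanium enolate, and this expels the C1 acetate to give the E enoate (C2 cis to C9, the less strained ring-cis alkene) without hydride or base; the cis-lactone holds both arms on one face, and with H7 eclipsing the C8–O bond C9 can only arrive from the C6 side, anti to C11, which sets 8S; closest known types are Giese/Porter radical macrocyclisation, titanocene-mediated C-glycosylation and radical allylation with Baylis–Hillman acetates.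

Step 10
Reactants: 17 macrocyclic tert-butyl enoate
Product: 18 (3aS,4S,6E,10S,11aS)-4-(chloroacetoxy)-10-methyl-3-methylidene-2-oxo-2,3,3a,4,5,8,9,10,11,11a-decahydrocyclodeca[b]furan-6-carboxylic acid
Conditions: CF3CO2H/CH2Cl2 1:4, 0 to 25 °C
Reagents that add atoms: none
Why: Acidolysis of the tert-butyl ester (E1 loss of isobutene), which leaves the lactone, the chloroacetate and both alkenes untouched.

Step 11
Reactants: 18 macrocyclic enoic acid
Product: 21 (3aS,4S,6E,10S,11aS)-6-(acetoxymethyl)-10-methyl-3-methylidene-2-oxo-2,3,3a,4,5,8,9,10,11,11a-decahydrocyclodeca[b]furan-4-yl chloroacetate, via mixed anhydride 19 (not isolated), via allylic alcohol 20 (not isolated)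
Conditions: i-BuOCOCl, N-methylmorpholine, THF, −20 °C; NaBH4, MeOH (dropwise), −40 °C; then Ac2O, Et3N, DMAP (cat.), CH2Cl2, 0 °C
Reagents that add atoms: acetic anhydride, CC(=O)OC(C)=O
Why: Mixed carbonic anhydride activation followed by borohydride reduction, where only the activated C14 carbonyl is reduced at −40 °C, and the primary allylic alcohol is acetylated at once so that no free hydroxyl competes later.

Step 12
Reactants: 21 chloroacetate
Product: 23 (3aS,4S,6E,10S,11aS)-6-(acetoxymethyl)-10-methyl-3-methylidene-2-oxo-2,3,3a,4,5,8,9,10,11,11a-decahydrocyclodeca[b]furan-4-yl hydroxyacetate, via formate 22 (not isolated)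
Conditions: HCO2Na (5 equiv), Bu4NI (20 mol %), DMF, 25 °C; then KHCO3 (10 mol %), MeOH, 0 °C, 30 min
Reagents that add atoms: sodium formate, [Na+].[O-]C=O
Why: SN2 displacement of the activated α-chloride by formate followed by methanolysis of the formate ester, which cleaves orders of magnitude faster than the acetate, the glycolate ester or the lactone; no stereocentre is touched.

**Compound list**
1 | 4-methylcyclohexanone | CC1CCC(=O)CC1 | starting material
2 | (5S)-5-methyloxepan-2-one | O1CC[C@@H](C)CCC1=O | intermediate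
3 | (4S)-6-hydroxy-4-methylhexanal | OCC[C@@H](C)CCC=O | intermediate
4 | tert-butyl acrylate | C=CC(=O)OC(C)(C)C | starting material
5 | tert-butyl (6S)-3,8-dihydroxy-6-methyl-2-methylideneoctanoate (C3 epimers) | OCC[C@@H](C)CCC(O)C(=C)C(=O)OC(C)(C)C | intermediate
6 | tert-butyl (6S)-3-hydroxy-6-methyl-2-methylidene-8-oxooctanoate | O=CC[C@@H](C)CCC(O)C(=C)C(=O)OC(C)(C)C | intermediate
7 | tert-butyl (6S)-3-acetoxy-6-methyl-2-methylidene-8-oxooctanoate | O=CC[C@@H](C)CCC(OC(C)=O)C(=C)C(=O)OC(C)(C)C | intermediate
8 | acrolein | C=CC=O | starting material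
9 | methyl acrylate | C=CC(=O)OC | starting material
10 | methyl 3-hydroxy-2-methylidenepent-4-enoate (racemic) | C=CC(O)C(=C)C(=O)OC | intermediate
11 | methyl (2Z)-2-(bromomethyl)penta-2,4-dienoate | C=C/C=C(\CBr)C(=O)OC | intermediate
12 | 1-tert-butyl 11-methyl (6S,8S,9S)-3-acetoxy-9-ethenyl-6-methyl-2,10-dimethylidene-8-(trimethylsilyloxy)undecanedioate | COC(=O)C(=C)[C@H](C=C)[C@@H](O[Si](C)(C)C)C[C@@H](C)CCC(OC(C)=O)C(=C)C(=O)OC(C)(C)C | intermediate
13 | 1-tert-butyl 11-methyl (6S,8S,9S)-3-acetoxy-9-ethenyl-8-hydroxy-6-methyl-2,10-dimethylideneundecanedioate | COC(=O)C(=C)[C@H](C=C)[C@@H](O)C[C@@H](C)CCC(OC(C)=O)C(=C)C(=O)OC(C)(C)C | intermediate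
14 | vinyl cis-lactone: tert-butyl (6S)-3-acetoxy-7-[(2S,3S)-3-ethenyl-4-methylidene-5-oxooxolan-2-yl]-6-methyl-2-methylideneheptanoate | C=C1C(=O)O[C@@H](C[C@@H](C)CCC(OC(C)=O)C(=C)C(=O)OC(C)(C)C)[C@H]1C=C | intermediate
15 | formyl cis-lactone: tert-butyl (6S)-3-acetoxy-7-[(2S,3S)-3-formyl-4-methylidene-5-oxooxolan-2-yl]-6-methyl-2-methylideneheptanoate | C=C1C(=O)O[C@@H](C[C@@H](C)CCC(OC(C)=O)C(=C)C(=O)OC(C)(C)C)[C@H]1C=O | intermediate
16 | 1-bromoalkyl chloroacetate of 15 (C8 epimers; C4, C6, C7 as in 15) | C=C1C(=O)O[C@@H](C[C@@H](C)CCC(OC(C)=O)C(=C)C(=O)OC(C)(C)C)[C@H]1C(Br)OC(=O)CCl | intermediate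
17 | macrocyclic tert-butyl enoate (3aS,4S,6E,10S,11aS; C8 chloroacetate) | C=C1C(=O)O[C@H]2C[C@@H](C)CC/C=C(/C(=O)OC(C)(C)C)C[C@H](OC(=O)CCl)[C@@H]12 | intermediate
18 | macrocyclic enoic acid (3aS,4S,6E,10S,11aS) | C=C1C(=O)O[C@H]2C[C@@H](C)CC/C=C(/C(=O)O)C[C@H](OC(=O)CCl)[C@@H]12 | intermediate
19 | isobutyl carbonic mixed anhydride of 18 | C=C1C(=O)O[C@H]2C[C@@H](C)CC/C=C(/C(=O)OC(=O)OCC(C)C)C[C@H](OC(=O)CCl)[C@@H]12 | intermediate
20 | C14 allylic alcohol (6-hydroxymethyl compound, C8 chloroacetate) | C=C1C(=O)O[C@H]2C[C@@H](C)CC/C=C(/CO)C[C@H](OC(=O)CCl)[C@@H]12 | intermediate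
21 | C14 acetate, C8 chloroacetate | C=C1C(=O)O[C@H]2C[C@@H](C)CC/C=C(/COC(C)=O)C[C@H](OC(=O)CCl)[C@@H]12 | intermediate
22 | C14 acetate, C8 (formyloxy)acetate | C=C1C(=O)O[C@H]2C[C@@H](C)CC/C=C(/COC(C)=O)C[C@H](OC(=O)COC=O)[C@@H]12 | intermediate
23 | CNP0156635.1, (3aS,4S,6E,10S,11aS)-6-(acetoxymethyl)-10-methyl-3-methylidene-2-oxo-decahydrocyclodeca[b]furan-4-yl hydroxyacetate | C=C1C(=O)O[C@H]2C[C@@H](C)CC/C=C(/COC(C)=O)C[C@H](OC(=O)CO)[C@@H]12 | target

**Total step count:** 12. **Longest linear sequence:** 10 (steps 1–4 and 7–12).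

**Three steps most likely to fail**

Step 9 (radical ring closure) is by far the riskiest.
- A ten-membered closure is slow. It must outrun hydrogen abstraction by the C8 radical, intermolecular addition to the α-methylene lactone of another molecule, and transannular attack of the C10 radical on C13.
- Compounds 15 and 16 can also enolise at C7.
- Fallback, from 15 back to 17, with the ring closed by metathesis instead:
  1. Aldehyde 15 is vinylated at C8 with vinyl bromide, CrCl2 and NiCl2 (1 mol %) in DMF to give the C8 allylic alcohol F1. The 8S epimer is separated.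
  2. F1 is esterified with chloroacetic anhydride and pyridine to the allylic chloroacetate F2.
  3. The second-generation Hoveyda–Grubbs catalyst in dilute toluene joins the new vinyl CH (which becomes C9) to C10, giving the C9=C10 cyclodecene acetate F3.
  4. Pd(PPh3)4 with HCO2H and Et3N delivers hydride to C9 with allylic transposition and loss of the C1 acetate, giving 17.

Step 7 (asymmetric allylation).
- A pentadienyl-type chromium reagent could react at the far terminus.
- The syn selectivity and the face selectivity on an α-unbranched aldehyde are both unproven for this bromide.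
- Fallback, from 11 back to 13, using a closed boron transition state instead of chromium:
  1. Bromide 11 is borylated with B2pin2, CuCl (5 mol %) and KOAc to the dienyl pinacol boronate F4, with the vinyl group still cis to the CH2B group.
  2. F4 adds to aldehyde 7 under catalysis by the chiral phosphoric acid (R)-TRIP in toluene. This gives hydroxy ester 13 directly, which lactonises to 14 as in step 7.

Step 11 (hydride chemoselectivity).
- Borohydride may reduce the α-methylene lactone in a conjugate sense or attack the chloroacetate.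
- Fallback, from 18 back to 20, going through the aldehyde so that only a very mild hydride step is needed:
  1. Acid 18 is coupled with ethanethiol (EDC, DMAP) to the S-ethyl thioester F5.
  2. F5 is reduced with Et3SiH and Pd/C (5 mol %) in acetone to the C14 enal F6.
  3. NaBH4 with CeCl3·7H2O in MeOH at −78 °C gives allylic alcohol 20, which is acetylated as before.

**Further compounds**
F1 | step 9 | C8 allylic alcohol from vinylation of 15 (8S; C4, C6, C7 as in 15) | C=C1C(=O)O[C@@H](C[C@@H](C)CCC(OC(C)=O)C(=C)C(=O)OC(C)(C)C)[C@H]1[C@@H](O)C=C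
F2 | step 9 | chloroacetate of F1 | C=C1C(=O)O[C@@H](C[C@@H](C)CCC(OC(C)=O)C(=C)C(=O)OC(C)(C)C)[C@H]1[C@@H](OC(=O)CCl)C=C
F3 | step 9 | C9=C10 cyclodecene with C1 acetate (ring-cis alkene; C4, C6, C7, C8 as in 17) | C=C1C(=O)O[C@H]2C[C@@H](C)CCC(OC(C)=O)/C(C(=O)OC(C)(C)C)=C\[C@H](OC(=O)CCl)[C@@H]12
F4 | step 7 | methyl (2E)-2-[(4,4,5,5-tetramethyl-1,3,2-dioxaborolan-2-yl)methyl]penta-2,4-dienoate | C=C/C=C(\CB1OC(C)(C)C(C)(C)O1)C(=O)OC
F5 | step 11 | S-ethyl thioester of 18 | C=C1C(=O)O[C@H]2C[C@@H](C)CC/C=C(/C(=O)SCC)C[C@H](OC(=O)CCl)[C@@H]12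
F6 | step 11 | C14 enal (6-formyl compound, C8 chloroacetate) | C=C1C(=O)O[C@H]2C[C@@H](C)CC/C=C(/C=O)C[C@H](OC(=O)CCl)[C@@H]12
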